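**Plan**

- Retrosynthetic cuts, in order: the 15 benzyl ethers and one C–Br (hydrogenolysis); the upper-unit C2–aryl (B ring) bond; the upper-unit C3–C4 and O1–C2(acyl) bonds, made together in a formal [4+2] of an o-quinone methide with a benzyloxyketene enolate; the upper C4–middle C8 bond (aryllithium + aldehyde); the middle C4–lower C6 bond.
- Enabling feature: upper C4 is a benzhydryl carbon between upper A-ring C4a and middle-unit C8, with the A-ring oxygen O1 ortho to it. Its hydroxy precursor dehydrates to the o-quinone methide O1=C8a–C4a=C4, whose termini C4 and O1 are exactly the atoms the C-ring joins to C3 and C2.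
- Forward order: lower and middle units joined (4β→6, halogen caps); upper A ring and C4 attached at middle C8; upper C-ring closed as a lactone; B ring added at C2; deprotection.
- Stereochemistry: lower and middle units come from (−)-epicatechin, and middle C4 from trans addition to the C4 cation. Upper C4 is set by the cinchona-bound enolate (catalyst control), upper C3 is trans to C4 (epimerisable lactone α-carbon), and upper C2 by aryl attack on the oxocarbenium ion anti to the C4 aryl group.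

Key step: step 8

Assumption: flavan numbering (O1, C2, C3, C4, C4a, C8a) is used for every unit; the carbinol centre of 11 and the anomeric centre of 16 are left undefined because both are destroyed in the next step.

**Route**

Step 1
Reactants: 1 (−)-epicatechin
Product: 2 penta-O-benzyl-(−)-epicatechin (3,5,7,3′,4′-pentabenzyl ether; 2R,3R)
Conditions: BnBr, K2CO3, DMF, rt; then NaH, 0 °C → rt (one pot)
Reagents that add atoms: benzyl bromide (BrCc1ccccc1)
Why: Williamson etherification, carbonate serving the four phenols and sodium hydride the hindered secondary 3-OH; no stereocentre is touched.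

Step 2
Reactants: 2 penta-O-benzyl-(−)-epicatechin
Product: 3 4β-(2-ethoxyethoxy)-penta-O-benzylepicatechin (2,3-cis-3,4-trans)
Conditions: DDQ, 2-ethoxyethanol, CH2Cl2, rt
Reagents that add atoms: 2-ethoxyethanol (CCOCCO)
Why: DDQ benzylic oxidation (hydride abstraction at C4 of the 5,7-dialkoxychroman) gives the C4 cation, which the alcohol should capture trans to the 3-benzyloxy group, the usual C4 activation of protected flavan-3-ols.

Step 3
Reactants: 3 4β-(2-ethoxyethoxy)-penta-O-benzylepicatechin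
Product: 4 8-iodo-4β-(2-ethoxyethoxy)-penta-O-benzylepicatechin
Conditions: NIS, CH2Cl2, −40 → 0 °C, dark
Reagents that add atoms: N-iodosuccinimide (O=C1CCC(=O)N1I)
Why: electrophilic aromatic iodination should occur at C8, the most nucleophilic free A-ring position; the iodine caps C8 against self-condensation and is the later handle for metalation.

Step 4
Reactants: 2 penta-O-benzyl-(−)-epicatechin
Product: 5 8-bromo-penta-O-benzylepicatechin
Conditions: NBS, CH2Cl2, −78 °C → rt
Reagents that add atoms: N-bromosuccinimide (O=C1CCC(=O)N1Br)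
Why: electrophilic aromatic bromination at C8 blocks that position, so this unit can later react only at C6 (halogen capping); the bromine is removed in the last step.

Step 5
Reactants: 4 8-iodo-4β-(2-ethoxyethoxy)-penta-O-benzylepicatechin; 5 8-bromo-penta-O-benzylepicatechin (excess)
Product: 6 8-iodo-penta-O-benzylepicatechin-(4β→6)-8-bromo-penta-O-benzylepicatechin
Conditions: BF3·OEt2, CH2Cl2, −78 → −30 °C; Et3N quench
Reagents that add atoms: none
Why: Lewis-acid-mediated Friedel–Crafts-type interflavan coupling, in which C6 of 5 (C8 blocked) attacks the C4 cation from 4 on the face trans to the 3-benzyloxy and 2-aryl groups, setting the 4β centre.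

Step 6
Reactants: 7 2,4,6-trihydroxybenzaldehyde
Product: 8 2,4-bis(benzyloxy)-6-hydroxybenzaldehyde
Conditions: BnBr (2.1 equiv), K2CO3, DMF, rt
Reagents that add atoms: benzyl bromide (BrCc1ccccc1)
Why: regioselective Williamson benzylation, one ortho-hydroxyl being expected to stay free because it is hydrogen-bonded to the formyl group.

Step 7
Reactants: 6 8-iodo-penta-O-benzylepicatechin-(4β→6)-8-bromo-penta-O-benzylepicatechin; 8 2,4-bis(benzyloxy)-6-hydroxybenzaldehyde
Product: 11 o-hydroxybenzhydrol (3,5-bis(benzyloxy)-2-[hydroxy(dimer-C8-yl)methyl]phenol; carbinol epimers), via lithium formylphenoxide 9 (not isolated), via dimer C8-aryllithium 10 (not isolated)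
Conditions: 8, LiHMDS (1 equiv), THF, −78 °C; 6, n-BuLi (1 equiv), THF, −78 °C; combine, −78 → −30 °C; aq NH4Cl; used crude
Reagents that add atoms: none
Why: iodine–lithium exchange is much faster at the aryl iodide than at the aryl bromide, and the aryllithium should add 1,2 to the aldehyde whose phenol is masked as its lithium salt, forming the upper C4–middle C8 bond.

Step 8
Reactants: 11 o-hydroxybenzhydrol; 12 benzyloxyacetyl chloride
Product: 15 (3R,4R)-3,5,7-tris(benzyloxy)-4-(dimer-C8-yl)chroman-2-one (3,4-trans lactone), via o-quinone methide 13 (not isolated), via benzyloxyketene 14 (not isolated)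
Conditions: PPTS (cat.), 4 Å MS, CH2Cl2, 0 °C; then i-Pr2NEt, O-benzoylquinine or O-benzoylquinidine (20 mol %; pseudo-enantiomer chosen to give 15), 12 by syringe pump, toluene/CH2Cl2, −78 → −30 °C; then DBU (cat.), 0 °C
Reagents that add atoms: none
Why: Acid-catalysed dehydration of 11 gives the o-quinone methide 13 (O1=C8a–C4a=C4) and dehydrochlorination of 12 gives ketene 14, to which the cinchona catalyst adds to form a zwitterionic ammonium enolate; its α-carbon (future C3) adds to the methide carbon C4 with rearomatisation, and the freed phenoxide O1 is acylated by the acylammonium, releasing the catalyst. The closest known reaction type is the chiral Lewis-base-catalysed formal [4+2] annulation of o-quinone methides with ketene (ammonium) enolates to 3,4-dihydrocoumarins. The six-membered lactone (O1, C2, C3, C4, C4a, C8a, the future C-ring with C2 at the acid oxidation level) closes stepwise: intermolecular Michael addition forms C3–C4, then 6-exo-trig O-acylation forms O1–C2. C4 is controlled by the catalyst-bound enolate attacking one face of the planar methide, the nearest substrate stereocentres being remote; C3 is set kinetically by the enolate face and, as the epimerisable lactone α-carbon, is expected to equilibrate under DBU to the more stable 3,4-trans isomer. Site selectivity is secured by the substrate, since C4 is the only electrophilic carbon and O1 the only free oxygen nucleophile (all other oxygens are benzylated); facial selectivity relies on the catalyst, the matched pseudo-enantiomer (benzoylquinine or benzoylquinidine) having to be identified; slow addition of 12 suppresses ketene dimerisation.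

Step 9
Reactants: 15 (3R,4R)-3,5,7-tris(benzyloxy)-4-(dimer-C8-yl)chroman-2-one
Product: 16 (3R,4R)-2-acetoxy-3,5,7-tris(benzyloxy)-4-(dimer-C8-yl)chroman (anomeric mixture)
Conditions: DIBAL-H, CH2Cl2, −78 °C; then pyridine, DMAP, Ac2O, −78 → 0 °C
Reagents that add atoms: acetic anhydride (CC(=O)OC(C)=O)
Why: reductive acetylation, DIBAL-H giving the aluminium hemiacetal that is acetylated in situ to the anomeric acetate without touching C3 or C4.

Step 10
Reactants: 16 (3R,4R)-2-acetoxy-3,5,7-tris(benzyloxy)-4-(dimer-C8-yl)chroman; 17 4-bromo-1,2-bis(benzyloxy)benzene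
Product: 20 penta-O-benzylepicatechin-(4β→8)-penta-O-benzylepicatechin-(4β→6)-8-bromo-penta-O-benzylepicatechin, via arylmagnesium bromide 18 (not isolated), via arylzinc bromide 19 (not isolated)
Conditions: 17, Mg, THF; ZnBr2; solvent switch to CH2Cl2; 16, BF3·OEt2, −78 → −20 °C
Reagents that add atoms: none
Why: C-aryl-glycosylation-type substitution, in which Lewis-acid ionisation of the acetate gives the C2 oxocarbenium ion and the arylzinc should attack the face anti to the pseudoaxial C4 aryl group, which is also cis to the 3-benzyloxy group, setting C2 (2,3-cis, 2,4-trans).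

Step 11
Reactants: 20 pentadeca-O-benzyl 8-bromo trimer
Product: 21 epicatechin-(4β→8)-epicatechin-(4β→6)-epicatechin (target)
Conditions: H2 (1 atm), Pd(OH)2/C, Et3N, THF/MeOH/H2O, rt
Reagents that add atoms: none
Why: catalytic hydrogenolysis should cleave the fifteen benzyl ethers and the aryl bromide (base trapping HBr) while leaving the interflavan bonds and all stereocentres intact.

**Compound list**

1 | (−)-epicatechin | Oc1cc(O)c2c(c1)O[C@H](c1ccc(O)c(O)c1)[C@H](O)C2 | starting material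
2 | penta-O-benzyl-(−)-epicatechin | c3ccccc3COc1cc(OCc3ccccc3)c2c(c1)O[C@H](c1ccc(OCc3ccccc3)c(OCc3ccccc3)c1)[C@H](OCc3ccccc3)C2 | intermediate
3 | 4β-(2-ethoxyethoxy)-penta-O-benzylepicatechin | c3ccccc3COc1cc(OCc3ccccc3)c2c(c1)O[C@H](c1ccc(OCc3ccccc3)c(OCc3ccccc3)c1)[C@H](OCc3ccccc3)[C@H]2OCCOCC | intermediate
4 | 8-iodo-4β-(2-ethoxyethoxy)-penta-O-benzylepicatechin | c3ccccc3COc1cc(OCc3ccccc3)c2c(c1I)O[C@H](c1ccc(OCc3ccccc3)c(OCc3ccccc3)c1)[C@H](OCc3ccccc3)[C@H]2OCCOCC | intermediate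
5 | 8-bromo-penta-O-benzylepicatechin | c3ccccc3COc1cc(OCc3ccccc3)c2c(c1Br)O[C@H](c1ccc(OCc3ccccc3)c(OCc3ccccc3)c1)[C@H](OCc3ccccc3)C2 | intermediate
6 | 8-iodo-penta-O-benzylepicatechin-(4β→6)-8-bromo-penta-O-benzylepicatechin | Ic1c(OCc3ccccc3)cc(OCc3ccccc3)c2c1O[C@H](c1ccc(OCc3ccccc3)c(OCc3ccccc3)c1)[C@H](OCc3ccccc3)[C@H]2c1c(OCc3ccccc3)c(Br)c2c(c1OCc3ccccc3)C[C@@H](OCc3ccccc3)[C@@H](c1ccc(OCc3ccccc3)c(OCc3ccccc3)c1)O2 | intermediate
7 | 2,4,6-trihydroxybenzaldehyde | O=Cc1c(O)cc(O)cc1O | starting material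
8 | 2,4-bis(benzyloxy)-6-hydroxybenzaldehyde | O=Cc1c(O)cc(OCc2ccccc2)cc1OCc2ccccc2 | intermediate
9 | lithium 3,5-bis(benzyloxy)-2-formylphenoxide | [Li+].[O-]c1cc(OCc2ccccc2)cc(OCc2ccccc2)c1C=O | intermediate
10 | C8-lithiated dimer (aryllithium from 6) | [Li]c1c(OCc3ccccc3)cc(OCc3ccccc3)c2c1O[C@H](c1ccc(OCc3ccccc3)c(OCc3ccccc3)c1)[C@H](OCc3ccccc3)[C@H]2c1c(OCc3ccccc3)c(Br)c2c(c1OCc3ccccc3)C[C@@H](OCc3ccccc3)[C@@H](c1ccc(OCc3ccccc3)c(OCc3ccccc3)c1)O2 | intermediate
11 | 3,5-bis(benzyloxy)-2-[hydroxy(dimer-C8-yl)methyl]phenol (carbinol epimers) | Oc1cc(OCc3ccccc3)cc(OCc3ccccc3)c1C(O)c1c(OCc3ccccc3)cc(OCc3ccccc3)c2c1O[C@H](c1ccc(OCc3ccccc3)c(OCc3ccccc3)c1)[C@H](OCc3ccccc3)[C@H]2c1c(OCc3ccccc3)c(Br)c2c(c1OCc3ccccc3)C[C@@H](OCc3ccccc3)[C@@H](c1ccc(OCc3ccccc3)c(OCc3ccccc3)c1)O2 | intermediate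
12 | benzyloxyacetyl chloride | O=C(Cl)COCc1ccccc1 | starting material
13 | o-quinone methide, 3,5-bis(benzyloxy)-6-[(dimer-C8-yl)methylidene]cyclohexa-2,4-dien-1-one | O=C1C=C(OCc3ccccc3)C=C(OCc3ccccc3)C1=Cc1c(OCc3ccccc3)cc(OCc3ccccc3)c2c1O[C@H](c1ccc(OCc3ccccc3)c(OCc3ccccc3)c1)[C@H](OCc3ccccc3)[C@H]2c1c(OCc3ccccc3)c(Br)c2c(c1OCc3ccccc3)C[C@@H](OCc3ccccc3)[C@@H](c1ccc(OCc3ccccc3)c(OCc3ccccc3)c1)O2 | intermediate
14 | benzyloxyketene | O=C=COCc1ccccc1 | intermediate
15 | (3R,4R)-3,5,7-tris(benzyloxy)-4-(dimer-C8-yl)chroman-2-one | c3ccccc3COc1cc(OCc3ccccc3)c2c(c1)OC(=O)[C@H](OCc3ccccc3)[C@H]2c1c(OCc3ccccc3)cc(OCc3ccccc3)c2c1O[C@H](c1ccc(OCc3ccccc3)c(OCc3ccccc3)c1)[C@H](OCc3ccccc3)[C@H]2c1c(OCc3ccccc3)c(Br)c2c(c1OCc3ccccc3)C[C@@H](OCc3ccccc3)[C@@H](c1ccc(OCc3ccccc3)c(OCc3ccccc3)c1)O2 | intermediate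
16 | (3R,4R)-2-acetoxy-3,5,7-tris(benzyloxy)-4-(dimer-C8-yl)chroman (anomers) | c3ccccc3COc1cc(OCc3ccccc3)c2c(c1)OC(OC(C)=O)[C@H](OCc3ccccc3)[C@H]2c1c(OCc3ccccc3)cc(OCc3ccccc3)c2c1O[C@H](c1ccc(OCc3ccccc3)c(OCc3ccccc3)c1)[C@H](OCc3ccccc3)[C@H]2c1c(OCc3ccccc3)c(Br)c2c(c1OCc3ccccc3)C[C@@H](OCc3ccccc3)[C@@H](c1ccc(OCc3ccccc3)c(OCc3ccccc3)c1)O2 | intermediate
17 | 4-bromo-1,2-bis(benzyloxy)benzene | Brc1ccc(OCc2ccccc2)c(OCc2ccccc2)c1 | starting material
18 | 3,4-bis(benzyloxy)phenylmagnesium bromide | Br[Mg]c1ccc(OCc2ccccc2)c(OCc2ccccc2)c1 | intermediate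
19 | 3,4-bis(benzyloxy)phenylzinc bromide | Br[Zn]c1ccc(OCc2ccccc2)c(OCc2ccccc2)c1 | intermediate
20 | penta-O-benzylepicatechin-(4β→8)-penta-O-benzylepicatechin-(4β→6)-8-bromo-penta-O-benzylepicatechin | c3ccccc3COc1cc(OCc3ccccc3)c2c(c1)O[C@H](c1ccc(OCc3ccccc3)c(OCc3ccccc3)c1)[C@H](OCc3ccccc3)[C@H]2c1c(OCc3ccccc3)cc(OCc3ccccc3)c2c1O[C@H](c1ccc(OCc3ccccc3)c(OCc3ccccc3)c1)[C@H](OCc3ccccc3)[C@H]2c1c(OCc3ccccc3)c(Br)c2c(c1OCc3ccccc3)C[C@@H](OCc3ccccc3)[C@@H](c1ccc(OCc3ccccc3)c(OCc3ccccc3)c1)O2 | intermediate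
21 | epicatechin-(4β→8)-epicatechin-(4β→6)-epicatechin | Oc1cc(O)c2c(c1)O[C@H](c1ccc(O)c(O)c1)[C@H](O)[C@H]2c1c(O)cc(O)c2c1O[C@H](c1ccc(O)c(O)c1)[C@H](O)[C@H]2c1c(O)cc2c(c1O)C[C@@H](O)[C@@H](c1ccc(O)c(O)c1)O2 | target

**Step count and risks**

Total steps: 11. Longest linear sequence: 9 (steps 1, 2, 3, 5, 7, 8, 9, 10, 11).

Most likely to fail, step 8: the conjugate addition to a methide carbon flanked by four ortho substituents may be slow, so ketene dimerisation, quinone methide oligomerisation or an uncatalysed background annulation could compete, and the chiral middle unit may work against the catalyst, giving poor facial selectivity at C4. The fallback abandons the de novo ring closure and uses the established interflavan coupling. It sets out from 6, which is deiodinated (n-BuLi, THF, −78 °C; MeOH) to the C8-unsubstituted dimer F1. F1 is coupled through its free C8 with the C4 cation from 4 (BF3·OEt2, CH2Cl2, −78 °C; the iodine cap prevents self-condensation of the electrophile) to give the 8-iodo pentadeca-O-benzyl trimer F2. Hydrogenolysis (H2, Pd(OH)2/C, Et3N) removes the benzyl groups and both halogens, and the route is rejoined at 21.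

Second, step 10: the C2 oxocarbenium ion may lose the C3 proton to give the 4H-chromene, or aryl transfer may be too slow or insufficiently face-selective. The fallback builds C2 through an open-chain intermediate and sets out from 15. 3,4-Bis(benzyloxy)phenyllithium (from 17 and n-BuLi, THF, −78 °C) opens the lactone to the hydroxy ketone F3. Chelation-controlled reduction (Zn(BH4)2, Et2O, −20 °C) should give the anti alcohol F4. Mitsunobu cyclisation (PPh3, DIAD, THF, 0 °C) closes O1–C2 with inversion to the 2,3-cis flavan, rejoining the route at 20.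

Third, step 7: halogen–metal exchange may not discriminate cleanly between iodide and bromide, and the hindered di-ortho-alkoxy aryllithium may be protonated instead of adding to the deactivated phenoxide aldehyde. The fallback reverses the polarity of the union and sets out from 6. Iodine–lithium exchange followed by DMF gives the 8-formyl dimer F5. Ortho-specific hydroxyalkylation of bromomagnesium 3,5-bis(benzyloxy)phenolate (from commercial 3,5-bis(benzyloxy)phenol and EtMgBr, toluene, rt) with F5 gives the same diol, rejoining the route at 11.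

**Further compounds**

F1 | step 8 | penta-O-benzylepicatechin-(4β→6)-8-bromo-penta-O-benzylepicatechin (deiodinated dimer) | c1c(OCc3ccccc3)cc(OCc3ccccc3)c2c1O[C@H](c1ccc(OCc3ccccc3)c(OCc3ccccc3)c1)[C@H](OCc3ccccc3)[C@H]2c1c(OCc3ccccc3)c(Br)c2c(c1OCc3ccccc3)C[C@@H](OCc3ccccc3)[C@@H](c1ccc(OCc3ccccc3)c(OCc3ccccc3)c1)O2
F2 | step 8 | 8-iodo-penta-O-benzylepicatechin-(4β→8)-penta-O-benzylepicatechin-(4β→6)-8-bromo-penta-O-benzylepicatechin | c3ccccc3COc1cc(OCc3ccccc3)c2c(c1I)O[C@H](c1ccc(OCc3ccccc3)c(OCc3ccccc3)c1)[C@H](OCc3ccccc3)[C@H]2c1c(OCc3ccccc3)cc(OCc3ccccc3)c2c1O[C@H](c1ccc(OCc3ccccc3)c(OCc3ccccc3)c1)[C@H](OCc3ccccc3)[C@H]2c1c(OCc3ccccc3)c(Br)c2c(c1OCc3ccccc3)C[C@@H](OCc3ccccc3)[C@@H](c1ccc(OCc3ccccc3)c(OCc3ccccc3)c1)O2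
F3 | step 10 | ring-opened hydroxy ketone, (2R,3R)-2-(benzyloxy)-3-[2,4-bis(benzyloxy)-6-hydroxyphenyl]-1-[3,4-bis(benzyloxy)phenyl]-3-(dimer-C8-yl)propan-1-one | Oc1cc(OCc3ccccc3)cc(OCc3ccccc3)c1[C@@H]([C@@H](OCc3ccccc3)C(=O)c1ccc(OCc3ccccc3)c(OCc3ccccc3)c1)c1c(OCc3ccccc3)cc(OCc3ccccc3)c2c1O[C@H](c1ccc(OCc3ccccc3)c(OCc3ccccc3)c1)[C@H](OCc3ccccc3)[C@H]2c1c(OCc3ccccc3)c(Br)c2c(c1OCc3ccccc3)C[C@@H](OCc3ccccc3)[C@@H](c1ccc(OCc3ccccc3)c(OCc3ccccc3)c1)O2
F4 | step 10 | anti benzylic alcohol from chelation-controlled reduction of F3 (carbinol carbon epimeric to C2 of 20) | Oc1cc(OCc3ccccc3)cc(OCc3ccccc3)c1[C@@H]([C@@H](OCc3ccccc3)[C@@H](O)c1ccc(OCc3ccccc3)c(OCc3ccccc3)c1)c1c(OCc3ccccc3)cc(OCc3ccccc3)c2c1O[C@H](c1ccc(OCc3ccccc3)c(OCc3ccccc3)c1)[C@H](OCc3ccccc3)[C@H]2c1c(OCc3ccccc3)c(Br)c2c(c1OCc3ccccc3)C[C@@H](OCc3ccccc3)[C@@H](c1ccc(OCc3ccccc3)c(OCc3ccccc3)c1)O2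
F5 | step 7 | 8-formyl-penta-O-benzylepicatechin-(4β→6)-8-bromo-penta-O-benzylepicatechin | O=Cc1c(OCc3ccccc3)cc(OCc3ccccc3)c2c1O[C@H](c1ccc(OCc3ccccc3)c(OCc3ccccc3)c1)[C@H](OCc3ccccc3)[C@H]2c1c(OCc3ccccc3)c(Br)c2c(c1OCc3ccccc3)C[C@@H](OCc3ccccc3)[C@@H](c1ccc(OCc3ccccc3)c(OCc3ccccc3)c1)O2
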